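The constants are hidden from you, so start from what the two closed runs give.

the same everywhere: initiator 31 mM
- gamma: substrate 0.31 M; partner 0.403 M; run made earlier
- eta: substrate 0.31 M; partner 0.81 M; run made earlier
- west: substrate 0.31 M; partner 0.403 M; everything together in a closed stirred flask, run for 20 min; time 20 min
- north-west: substrate 0.31 M; partner 0.403 M; a single well-mixed tank run continuously and read at steady state, 20 min in it on average
- north-east: substrate 0.31 M (fed, over 16.0 min); partner 0.403 M; a stirred flask in which substrate is dosed at a steady rate over 16.0 min without added volume, worked up at 20 min; time 20 min
- north: substrate 0.31 M; partner 0.403 M (fed, over 16.0 min); all but partner at the start; partner goes in evenly over 16.0 min, the run ends at 20 min; time 20 min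

- gamma (time / min: product / %): 2.00: 29.0; 5.00: 33.2; 10.0: 32.4; 15.0: 33.9; 20.0: 33.1
- eta (time / min: product / %): 0.333: 7.8; 1.00: 18.6; 2.00: 35.1; 3.00: 37.3; 4.00: 38.5

(scatter of a reading: 1 percentage point)

- the stated concentrations are those of everything mixed, before any reaction; amounts are the same in each set-up
- the feed brings no volume worth counting
- the earlier runs were made in a closed, stirred flask
- a reading or a percentage of product counts all its forms, free or not

* the set-up with the highest amount of product at the outlet or at the end, in percent of the substrate put in ("none" if the first two lie within 2 percentage points) (west / north-west / north-east / north / none)
* amount of product at the outlet or at the end, in percent of the substrate put in, west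
* amount of product at the outlet or at the end, in percent of the substrate put in, north-west
* amount of product at the outlet or at the end, in percent of the substrate put in, north-east
* amount of product at the outlet or at the end, in percent of the substrate put in, north

Read the last row of each table. Gamma's last reading, at 20.0 min, is 33.1% and eta's, at 4.00 min, is 38.5%: eta had twice the partner, and a different time, with just 5.4 percentage points between the two.

So follow one partner molecule. Assume each last reading marks the end of partner: the molecule either became product or was lost. Gamma made 0.103 M of product, so partner lost per product made is 2.93; call this the waste ratio, the inverse of a selectivity. Read so, a partner molecule in gamma became product about a quarter of the time.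

Eta, by its last reading, had made 0.119 M, which gives a waste ratio of 5.79, twice gamma's. These are readings, with their scatter, but across these two runs the ratio moved in step with c(partner). I therefore take the loss to grow with c(partner) and the path to product not to.

My own reckoning follows. West repeats gamma. The tank and north hold c(partner) down, so their waste ratios should fall and their product rise. North-east puts full c(partner) against a c(substrate) that starts at nothing; if the path to product needs substrate, its waste ratio climbs. North starts at full c(substrate), while the tank runs at its outlet value. My order is north, north-west, west, north-east.

The forecast gives none as best, with 33.2% for west, 31% for north-west, 31% for north-east and 25% for north, arguing “Slow partner feeding keeps partner low, which lowers turnovers, so about 25%.” It puts north lowest, where my order has it first.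

The simulation puts north first; these are the steps behind it.

    initiator → 2 initiating radical (k = 1.03 × 10⁻⁴ s⁻¹)
    substrate + initiating radical → capped initiator + first chain carrier (k = 4.71 × 10⁵ L mol⁻¹ s⁻¹)
    partner + first chain carrier ⇌ product + second chain carrier (K = 1.80, k = 6.05 × 10⁵ L mol⁻¹ s⁻¹)
    substrate + second chain carrier → released group + first chain carrier (k = 18300 L mol⁻¹ s⁻¹)
    2 first chain carrier → ended chains A (k = 3.00 × 10⁸ L mol⁻¹ s⁻¹)
    2 second chain carrier → ended chains B (k = 9.00 × 10⁷ L mol⁻¹ s⁻¹)
    partner + product ⇌ idle adduct, settled at all times (K = 78.0 L mol⁻¹)
    partner → decomposed reagent (k = 0.0182 s⁻¹)

North gives 47.9%, against 33.8% for west, 35.6% for north-west and 6.59% for north-east. At 0.592 min in north-east, partner went to decomposed reagent 83 times as fast as by the forward step to product alone. Counted as decomposed reagent per product, the waste ratio is 1.43 in north and 18.7 in north-east, against the 2.93 read from gamma. The neighbour flask, north-east with 0.0077 M of initiator, holds 0.390 M of decomposed reagent and gives 4.13% of product, a waste ratio of 30.4.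

Readings and results stem from a simulated flask on assumed constants, and the scatter is random.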